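The data stem from a simulated flask for substances that don't exist, and the scatter is random.

Thursday's chemist left you one run, and from it you must judge four flasks. On the proposed steps, solid Q dissolves to E, Z turns E into G, G closes to the ring L, and E with G gives J and D.

the same everywhere: Q 0.050 M

| flask | Z | temperature | remark | time |
|---|---|---|---|---|
| Thursday's | 1.7 equiv | 70 °C | run made earlier |  |
| autumn | 1.10 equiv |  | at 20 °C until 20 min, from then on at 70 °C | 40 min |
| spring | 1.10 equiv | 70 °C |  | 40 min |
| noon | 1.10 equiv | 45 °C |  | 40 min |
| winter | 1.10 equiv | 20 °C |  | 40 min |

Thursday's run (percent of the Q charged): time / min: L / % = 0.333: 0; 1.00: 0.3; 2.00: 4.1; 3.00: 10.5; 4.00: 16.8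

(scatter of a reading: 0.5 percentage points)

- a species is counted by the Q in it: one J or D counts as two
- given per volume of solution although it is solid: Q
- steps that have been proposed: E + Z -> G; G -> L; E + G -> J; E + G -> D; Q <-> E
- at the start none of Q is in solution
- what has only dissolved of Q counts as not reacted
- the earlier runs do not show what temperature does; that part of a forecast is a guess

* which flask leads in amount of L, in percent of the Q charged ("all alike" within 1.5 percentage points) (autumn / spring / noon / winter / all alike)
* how much L is there at the end, in percent of the Q charged: autumn
* how much L is there at the end, in percent of the Q charged: spring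
* how much L is there at the end, in percent of the Q charged: noon
* how much L is there at the end, in percent of the Q charged: winter

Between 2.00 min and 4.00 min, L climbs from 4.1 % to 16.8 %. Carry that reading through spring's 40 min and it contradicts the charge:

pace = 0.0635 min⁻¹, as a fraction of the charge

pace × time = 254 % of the charge

Yet L cannot pass 100 %. So ask for the end state first. With 1.10 equiv of Z, Q is the limiting reagent, and the end is the charge shared among L, J and D. A pace says nothing of that share, only how soon the end comes. So turn it into the passage time, the time the whole charge would need at the steady pace:

passage time = 1 / pace = 15.7 min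

spring: time / passage time = 2.55

autumn, hot part: time / passage time = 1.27

The pace was read at 1.7 equiv of Z, so expect some stretch at 1.10 equiv. Still, my reckoning says spring and autumn both end finished, since their hot time exceeds the passage time. Their answers are then shares, not a matter of time. The earlier runs do not show what temperature does, and for noon and winter I give no number.

The forecast names spring, with L at 52 % in autumn, 65 % in spring, 50 % at noon and 20 % in winter. It holds that at the hot temperature “everything finishes well within 40 min”.

The flasks give spring as leader, with L at 64.6 % in autumn, 74.9 % in spring, 25.6 % at noon and 0.599 % in winter.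

    E + Z → G (k = 0.200 M⁻¹ s⁻¹, Ea = 64.0 kJ mol⁻¹)
    G → L (k = 0.00850 s⁻¹, Ea = 97.0 kJ mol⁻¹)
    E + G → J (k = 0.0170 M⁻¹ s⁻¹, Ea = 83.0 kJ mol⁻¹)
    E + G → D (k = 0.170 M⁻¹ s⁻¹, Ea = 45.0 kJ mol⁻¹)
    Q ⇌ E, rate k5*(cs5 - [E]) while solid is left; crystals form when [E] > cs5 (solubility = 31.0 mM, k = 0.00370 s⁻¹)
    (constants at 70 °C)

The passage time held at the hot temperature: spring has L at 71.2 % after 20.0 min and 75.1 % after 400 min, and autumn goes from 64.6 % after 40.0 min to 65.8 % after 400 min. The forecast parts from noon, whose L is 25.6 % after 40.0 min but 43.3 % after 400 min. Now a neighbour, winter kept at 35 °C: L reaches 7.78 % in 40.0 min, so its passage time, taken at the mean pace of that flask, is 514 min, far longer than its time. That flask ends with E at 20.3 %, G at 23.6 % and D at 47.3 %.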